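The pitfall in these flasks was to rank them by temperature: left-handed product has a ceiling. Left-handed substrate is half of the charge, so its product cannot pass 50.0%. The blue run stood level near there, reading 52% and then 52%. So I asked how fast that ceiling is approached.

| flask | left-handed substrate | right-handed substrate | gas | free catalyst | temperature | remark | time |
|---|---|---|---|---|---|---|---|
| blue | 0.15 M | 0.15 M | 14 mM (held) | 0.60 mM | 50 °C | run made earlier |  |
| grey | 0.60 M | 0.60 M | 14 mM (held) | 0.60 mM | 72 °C | run made earlier |  |
| amber | 0.30 M | 0.30 M | 14 mM (held) | 0.30 mM | 50 °C | run made earlier |  |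
| winter | 0.30 M | 0.30 M | 14 mM (held) | 0.60 mM | 60 °C |  | 80 min |
| autumn | 0.30 M | 0.30 M | 14 mM (held) | 0.60 mM | 80 °C |  | 80 min |
| summer | 0.30 M | 0.30 M | 14 mM (held) | 0.60 mM |  | at 80 °C until 25 min, from then on at 40 °C | 80 min |
| dusk | 0.30 M | 0.30 M | 14 mM (held) | 0.60 mM | 40 °C |  | 80 min |

| run | time / min | left-handed product / % | left-handed substrate / % |
|---|---|---|---|
| blue | 6.00 | 10 | 39 |
| blue | 10.0 | 17 | 35 |
| blue | 15.0 | 26 | 22 |
| blue | 30.0 | 43 | 7 |
| blue | 50.0 | 52 | 3 |
| blue | 80.0 | 52 | 3 |
| grey | 2.00 | 2 | 47 |
| grey | 3.00 | 2 | 50 |
| grey | 6.00 | 4 | 45 |
| grey | 12.0 | 6 | 45 |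
| grey | 15.0 | 7 | 41 |
| grey | 30.0 | 17 | 36 |
| amber | 6.00 | 7 | 45 |
| amber | 20.0 | 16 | 36 |
| amber | 30.0 | 27 | 24 |
| amber | 50.0 | 39 | 9 |
| amber | 80.0 | 46 | 1 |

(scatter of a reading: 1.5 percentage points)

- the best flask by amount of left-handed product, in percent of the left-handed substrate and right-handed substrate together charged; "all alike" if 1.5 percentage points covers them all (winter / autumn / summer / dusk / all alike)
- amount of left-handed product at the end, in percent of the left-handed substrate and right-handed substrate together charged, winter
- amount of left-handed product at the end, in percent of the left-handed substrate and right-handed substrate together charged, autumn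
- amount of left-handed product at the end, in percent of the left-handed substrate and right-handed substrate together charged, summer
- amount of left-handed product at the end, in percent of the left-handed substrate and right-handed substrate together charged, dusk

- free catalyst is single-handed; left-handed substrate and right-handed substrate are mirror images of each other, charged as a racemate, each of them at the stated concentration
- at the start none of reagent is dissolved
- the numbers in the tables scatter with a standard deviation of 1.5 percentage points
- steps under discussion: free catalyst + left-handed substrate <-> catalyst intermediate A; free catalyst + right-handed substrate <-> catalyst intermediate B; reagent + catalyst intermediate A -> free catalyst + left-handed product; reagent + catalyst intermediate B -> free catalyst + right-handed product; gas <-> reagent; 2 reagent -> self-condensation product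

Each catalytic turn takes one reagent, and no reagent is dissolved at the start. I solved two extreme versions.

In the gas-fed version, reagent is taken as it dissolves, which makes the gas passage the rate-limiting step, and product grows in a straight line. The blue run gives its slope:

r = 5.20 mM min⁻¹

The grey run at 72 °C gave 6.80 mM min⁻¹, more than blue at 50 °C, but by a factor of 1.31. From r I carried one quantity:

t(fill) = c(left-handed substrate) / r = 57.7 min

This fill time, the time for the gas to feed as much reagent as there is left-handed substrate charged, is shorter than the 80 min allowed, so this version reaches the ceiling.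

In the catalyst-fed version, reagent is plentiful and the rate follows c(left-handed substrate). Blue has the same catalyst charge and gives a time constant of 28.8 min, so this version gives at the end:

46.9%

For blue at 30.0 min the catalyst-fed version gives 32.3%, less than the reading of 43%, while the gas-fed version has reached the ceiling of 50.0% by then. The reading lies between them and nearer the gas-fed version, so I placed the flasks there. Dusk, at 40 °C, is colder than any run, so I trusted it least.

The forecast said all alike, with 49%, 49%, 49% and 47% for winter, autumn, summer and dusk, holding that “the step limiting the rate is the supply of reagent from the gas”.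

The flasks gave all alike: 50.0%, 50.0%, 49.5% and 49.3%.

    free catalyst + left-handed substrate ⇌ catalyst intermediate A (K = 2.20 L mol⁻¹, k = 3000 L mol⁻¹ min⁻¹, Ea = 51.0 kJ mol⁻¹, ΔH = −6.00 kJ mol⁻¹)
    free catalyst + right-handed substrate ⇌ catalyst intermediate B (K = 0.930 L mol⁻¹, k = 1000 L mol⁻¹ min⁻¹, Ea = 36.0 kJ mol⁻¹, ΔH = 7.00 kJ mol⁻¹)
    reagent + catalyst intermediate A → free catalyst + left-handed product (k = 58000 L mol⁻¹ min⁻¹, Ea = 35.0 kJ mol⁻¹)
    reagent + catalyst intermediate B → free catalyst + right-handed product (k = 1800 L mol⁻¹ min⁻¹, Ea = 56.0 kJ mol⁻¹)
    gas ⇌ reagent, rate k5*(csat - [reagent]) (kL = 0.490 min⁻¹)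
    2 reagent → self-condensation product (k = 4.00 L mol⁻¹ min⁻¹, Ea = 50.0 kJ mol⁻¹)
    (constants at 80 °C)

In winter at 40.0 min, with left-handed substrate at 10.7%, reagent stood at 0.00304 M and left-handed product at 39.3%. By 80.0 min, left-handed substrate was down to 0.00762%, reagent had risen to 0.0117 M and right-handed product stood at 4.21%. Summer's answer moves by 5 points when read at 52.6 min, a time shorter than the fill time.

Dusk read at 150 min stands at 2.60 fill times, so the reckoning gives the ceiling, 50.0%. The computed flask gave 50.0%, with 0% of the charged left-handed substrate still unbound.

The numbers in the tables come from a simulation on assumed constants; the scatter is artificial.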